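One decade of concentration is the unit to work in.

| flask | first end groups | second end groups | temperature | remark | time |
|---|---|---|---|---|---|
| Saturday's | 0.051 M | 1.05 equiv | 45 °C | run made earlier |  |
| Wednesday's | 0.025 M | 1.05 equiv | 56 °C | run made earlier |  |
| Monday's | 0.10 M | 1.05 equiv | 45 °C | run made earlier |  |
| elm | 0.051 M (fed, over 15 min) | 1.05 equiv | 50 °C | all else is in the flask from the start; the feed brings no volume worth counting | 40 min |
| ash | 0.051 M (fed, over 15 min) | 1.05 equiv |  | the addition at 30 °C, then warmed to 50 °C; the feed brings no volume worth counting | 40 min |
| birch | 0.051 M | 1.05 equiv (fed, over 15 min) | 50 °C | all else is in the flask from the start; the feed brings no volume worth counting | 40 min |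
| cedar | 0.051 M | 1.05 equiv (fed, over 4.0 min) | 50 °C | all else is in the flask from the start; the feed brings no volume worth counting | 40 min |
| oak | 0.051 M | 1.05 equiv (in portions, 2, over 15 min) | 50 °C | first portion at the start, last at 15 min | 40 min |

- Saturday's (time / min: links / %): 5.00: 40; 10.0: 47; 15.0: 46; 20.0: 47; 25.0: 47
- Wednesday's (time / min: links / %): 6.00: 31; 12.0: 35; 20.0: 37; 25.0: 39; 30.0: 40
- Monday's (time / min: links / %): 2.50: 44; 5.00: 54; 10.0: 57; 15.0: 57; 30.0: 46

(scatter of a reading: 1.5 percentage points)

- what is said of links includes idle adduct
- on the list of suspects stand: links <-> isomer of the product; first end groups + second end groups -> rings; first end groups + second end groups -> links; second end groups + links <-> idle adduct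

- which flask leads in amount of links, in percent of the first end groups charged ("all alike" within 1.5 percentage points) (elm / ash / birch / cedar / oak / all alike)
- how much links is there at the end, in percent of the first end groups charged: elm
- how much links is there at the end, in percent of the first end groups charged: ash
- how much links is there at the end, in percent of the first end groups charged: birch
- how much links is there at the end, in percent of the first end groups charged: cedar
- how much links is there at the end, in percent of the first end groups charged: oak

**What do the earlier runs give?** Saturday's and Monday's stand at one temperature. Monday's reading of 57% at 0.10 M is higher than Saturday's 47% at 0.051 M.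

**Put that in one number.** Take the yield slope, the decades of links share gained per decade of concentration 0.286. It is a reading on two points, each with a scatter of 1.5 percentage points. It is an apparent selectivity order.

**Does it survive a third run?** From Saturday's reading, the slope gives 38.3% at 0.025 M. Wednesday's last reading is 40%, at 56 °C.

**Whose concentration is it?** That is the weak spot. These runs kept the end groups near equal, so they cannot say. My bet is c(second end groups).

**Then what do you commit to?** Elm has its second end groups in from the start, so I keep Saturday's 47%. In birch, I take c(second end groups) over the feed as half of the charge. That gives 38.5%, a ratio of birch to elm of 0.820. I expect elm or ash to lead.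

The forecast differs: elm 30%, ash 34%, birch 27%, cedar 39%, oak 38%, with cedar leading. Its ground: “Any slow feed then starves links, giving about 20–30%”.

The flasks give elm 42.5%, ash 44.0%, birch 35.4%, cedar 40.4% and oak 35.9%, so ash leads.

    links ⇌ isomer of the product (K = 0.870, k = 0.0780 min⁻¹, Ea = 107 kJ mol⁻¹, ΔH = −79.0 kJ mol⁻¹)
    first end groups + second end groups → rings, rate k2*[first end groups] as long as [second end groups] is above zero (k = 0.0200 min⁻¹, Ea = 100 kJ mol⁻¹)
    first end groups + second end groups → links (k = 4.20 L mol⁻¹ min⁻¹, Ea = 43.0 kJ mol⁻¹)
    second end groups + links ⇌ idle adduct, settled at all times (K = 6.90 L mol⁻¹, ΔH = −45.0 kJ mol⁻¹)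
    (constants at 50 °C)

Birch over elm stands at 0.833, close to the slope's 0.820, though both my levels were high. By 15.0 min, birch held rings at 21.0%, more than elm's 7.24%, and 81% of its rings turnover lay behind it at 20.0 min. Free links and isomer of the product then relaxed with a half-life of 4.13 min, short against 40 min, leaving birch at 27.2% isomer of the product. From birch, the slope gives 27.1% for the same recipe at 0.020 M. That neighbour flask holds 26.8% links beside 37.3% rings.

The runs were generated by integration on assumed constants; scatter was added.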